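**Strategy.** The route rests on cutting the C6–C7 bond, which joins the lactone carbinol carbon to the tertiary carbinol carbon and is shared by the ten-membered carbocycle and the α-methylene-γ-lactone. Both carbons are carbonyl carbons in the precursor, a linear (Z,Z)-dienal ending in a 2-methylene-3-oxo ester (C13=C11–C7=O). CrCl2/Me3SiCl turns this enone into a γ-silyloxy allylchromium, so the C7 carbonyl carbon becomes nucleophilic and adds to the C6 aldehyde. One operation closes the cyclodecadiene, sets C6 and C7, keeps the C11=C13 methylene and triggers lactonisation. Nerol, D-tartrate and methyl acrylate supply the skeleton; C8 comes from the tartrate.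

Key step: step 12

Remark: atoms carry germacranolide numbers (C6 lactone carbinol, C7 tertiary carbinol, C8 angelate carbon, C9 ketone, C11/C12/C13 the α-methylene lactone carbons); the C7 carbinol of 15 and 16 is carried as an epimer mixture that the oxidation in step 11 erases.

**Step 1**
Reactants: 1 nerol
Product: 2 neryl tert-butyldimethylsilyl ether
Conditions: TBSCl, imidazole, CH2Cl2, 0 °C to rt
Reagents that add atoms: tert-butyldimethylsilyl chloride, CC(C)(C)[Si](C)(C)Cl
Why: Imidazole-mediated silyl ether formation masks O6 with a group that survives ylide, hydride and amine conditions and is later removed by fluoride.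

**Step 2**
Reactants: 2 neryl tert-butyldimethylsilyl ether
Product: 4 (Z)-6-[(tert-butyldimethylsilyl)oxy]-4-methylhex-4-en-1-ol, via aldehyde 3 (not isolated)
Conditions: O3 (1 equiv), pyridine, CH2Cl2–MeOH, −78 °C; then NaBH4, −78 to 0 °C
Reagents that add atoms: ozone, [O-][O+]=O
Why: Chemoselective ozonolysis with reductive work-up, in which the electron-rich terminal isopropylidene olefin should react faster than the olefin deactivated by the allylic silyloxy group, and NaBH4 reduces the peroxidic products to the primary alcohol.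

**Step 3**
Reactants: 4 (Z)-6-[(tert-butyldimethylsilyl)oxy]-4-methylhex-4-en-1-ol
Product: 5 (Z)-tert-butyl[(6-iodo-3-methylhex-2-en-1-yl)oxy]dimethylsilane
Conditions: I2, PPh3, imidazole, CH2Cl2, 0 °C
Reagents that add atoms: iodine, II
Why: Appel-type iodination replaces the primary hydroxyl by SN2 attack of iodide on the oxyphosphonium ion and leaves the allylic silyl ether intact.

**Step 4**
Reactants: 5 (Z)-tert-butyl[(6-iodo-3-methylhex-2-en-1-yl)oxy]dimethylsilane
Product: 6 [(Z)-6-[(tert-butyldimethylsilyl)oxy]-4-methylhex-4-en-1-yl]triphenylphosphonium iodide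
Conditions: PPh3, MeCN, 80 °C
Reagents that add atoms: triphenylphosphine, c1ccc(cc1)P(c1ccccc1)c1ccccc1
Why: SN2 quaternisation of triphenylphosphine by the unhindered primary iodide gives the Wittig salt.

**Step 5**
Reactants: 7 dimethyl (4S,5S)-2,2-dimethyl-1,3-dioxolane-4,5-dicarboxylate (dimethyl 2,3-O-isopropylidene-D-tartrate)
Product: 8 potassium (4S,5S)-5-(methoxycarbonyl)-2,2-dimethyl-1,3-dioxolane-4-carboxylate
Conditions: KOH (1.0 equiv), MeOH, 0 °C to rt
Reagents that add atoms: potassium hydroxide, [K+].[OH-]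
Why: Mono-saponification of the C2-symmetric diester, because the first carboxylate retards the second hydrolysis; the trans stereocentres are the stable arrangement and are not at risk.

**Step 6**
Reactants: 8 potassium (4S,5S)-5-(methoxycarbonyl)-2,2-dimethyl-1,3-dioxolane-4-carboxylate
Product: 10 methyl (4S,5S)-5-acetyl-2,2-dimethyl-1,3-dioxolane-4-carboxylate, via acid chloride 9 (not isolated)
Conditions: (COCl)2, cat. DMF, CH2Cl2, 0 °C; then Me2CuLi, Et2O, −78 °C
Reagents that add atoms: lithium dimethylcuprate, [Li+].C[Cu-]C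
Why: Acid chloride formation followed by cuprate acylation should stop at the methyl ketone, since Me2CuLi does not add to ketones or esters at −78 °C.

**Step 7**
Reactants: 6 [(Z)-6-[(tert-butyldimethylsilyl)oxy]-4-methylhex-4-en-1-yl]triphenylphosphonium iodide; 10 methyl (4S,5S)-5-acetyl-2,2-dimethyl-1,3-dioxolane-4-carboxylate
Product: 12 methyl (4S,5R)-5-[(2Z,6Z)-8-[(tert-butyldimethylsilyl)oxy]-6-methylocta-2,6-dien-2-yl]-2,2-dimethyl-1,3-dioxolane-4-carboxylate, via ylide 11 (not isolated)
Conditions: 6, KN(SiMe3)2, THF, −78 °C; then 10, −78 °C to rt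
Reagents that add atoms: none
Why: Wittig olefination of an α-alkoxy ketone with a non-stabilised ylide is Z-selective for the trisubstituted olefin (the ylide chain ends cis to the alkoxy-bearing carbon C9), which is the required 1(10)Z geometry, and the ketone reacts far faster than the ester.

**Step 8**
Reactants: 12 methyl (4S,5R)-5-[(2Z,6Z)-8-[(tert-butyldimethylsilyl)oxy]-6-methylocta-2,6-dien-2-yl]-2,2-dimethyl-1,3-dioxolane-4-carboxylate
Product: 13 (4S,5R)-5-[(2Z,6Z)-8-[(tert-butyldimethylsilyl)oxy]-6-methylocta-2,6-dien-2-yl]-2,2-dimethyl-1,3-dioxolane-4-carbaldehyde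
Conditions: i-Bu2AlH (1.1 equiv), CH2Cl2, −78 °C; MeOH, aq. KNaC4H4O6
Reagents that add atoms: none
Why: Partial hydride reduction of the α-alkoxy ester stops at the aldehyde because the chelated aluminium hemiacetal survives at −78 °C until work-up, and C8 in the trans-dioxolane is not epimerised.

**Step 9**
Reactants: 13 (4S,5R)-5-[(2Z,6Z)-8-[(tert-butyldimethylsilyl)oxy]-6-methylocta-2,6-dien-2-yl]-2,2-dimethyl-1,3-dioxolane-4-carbaldehyde; 14 methyl acrylate
Product: 15 methyl 2-{hydroxy[(4R,5R)-5-[(2Z,6Z)-8-[(tert-butyldimethylsilyl)oxy]-6-methylocta-2,6-dien-2-yl]-2,2-dimethyl-1,3-dioxolan-4-yl]methyl}prop-2-enoate (both carbinol epimers)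
Conditions: DABCO, methyl acrylate (excess), MeOH, rt
Reagents that add atoms: none
Why: Morita–Baylis–Hillman reaction, in which the DABCO–acrylate zwitterion adds to the reactive α-alkoxy aldehyde and installs C11, C12 and C13 in one step; the new carbinol C7 is formed without control because step 11 oxidises it.

**Step 10**
Reactants: 15 methyl 2-{hydroxy[(4R,5R)-5-[(2Z,6Z)-8-[(tert-butyldimethylsilyl)oxy]-6-methylocta-2,6-dien-2-yl]-2,2-dimethyl-1,3-dioxolan-4-yl]methyl}prop-2-enoate
Product: 16 methyl 2-{hydroxy[(4R,5R)-5-[(2Z,6Z)-8-hydroxy-6-methylocta-2,6-dien-2-yl]-2,2-dimethyl-1,3-dioxolan-4-yl]methyl}prop-2-enoate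
Conditions: HF·pyridine, pyridine, THF, 0 °C to rt
Reagents that add atoms: none
Why: Fluoride-mediated desilylation frees the primary allylic alcohol, and the pyridine buffer leaves the acetonide and the acrylate untouched.

**Step 11**
Reactants: 16 methyl 2-{hydroxy[(4R,5R)-5-[(2Z,6Z)-8-hydroxy-6-methylocta-2,6-dien-2-yl]-2,2-dimethyl-1,3-dioxolan-4-yl]methyl}prop-2-enoate
Product: 17 methyl 2-{[(4S,5R)-2,2-dimethyl-5-[(2Z,6Z)-6-methyl-8-oxoocta-2,6-dien-2-yl]-1,3-dioxolan-4-yl]carbonyl}prop-2-enoate
Conditions: Dess–Martin periodinane (3 equiv), NaHCO3, CH2Cl2, 0 °C; cold filtration, used at once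
Reagents that add atoms: none
Why: Dess–Martin oxidation converts both allylic alcohols in one operation (primary to the Z-enal, Baylis–Hillman carbinol to the 2-methylene-3-oxo ester) under buffered, cold, non-basic conditions that should preserve the enal geometry and C8.

**Step 12**
Reactants: 17 methyl 2-{[(4S,5R)-2,2-dimethyl-5-[(2Z,6Z)-6-methyl-8-oxoocta-2,6-dien-2-yl]-1,3-dioxolan-4-yl]carbonyl}prop-2-enoate
Product: 20 (6S,7R,8S,9R)-7-hydroxy-8,9-(isopropylidenedioxy)-(1(10)Z,4Z)-germacra-1(10),4,11(13)-trien-12,6-olide, via allylchromium species 18 (not isolated), via silyl ether hydroxy ester 19 (not isolated)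
Conditions: CrCl2 (8 equiv), Me3SiCl (4 equiv), THF–DMF, slow addition of 17 (final 2 mM), 0 °C to rt; then 0.5 M HCl–THF, 0 °C
Reagents that add atoms: none
Why: Divalent chromium with Me3SiCl reduces the doubly activated enone C13=C11–C7=O in two single-electron transfers to the γ-silyloxy allylchromium 18 (trivalent chromium on C13), which reverses the polarity of the C7 carbonyl carbon; C7 then attacks the C6 aldehyde through a six-membered chair (Zimmerman–Traxler) transition state, and the acidic work-up cleaves the O–SiMe3 bond and lets O6 lactonise onto the methyl ester. The closest known reactions are the chromium dichloride/silyl chloride cross-pinacol-type coupling of vinyl ketones with aldehydes and the Nozaki–Hiyama–Kishi macro-allylation with 2-(alkoxycarbonyl)allylchromium reagents. The ten-membered carbocycle closes by 10-exo-trig addition to the C=O group and the lactone by 5-exo-trig acyl substitution. The C6/C7 relation is expected from the chair, with C5 of the aldehyde equatorial, the silyloxy group (trans to CH2Cr, cis to the ester, from the s-trans enone) equatorial and C8 axial, which places 6-H and 7-OH cis on the lactone; the face of C7 is governed by C8, whose hydrogen eclipses the enol ether double bond (minimal A1,3 strain) so that the tether through C9 delivers the aldehyde syn to C9 and anti to O8, giving 7-OH cis to O8. The step needs reduction of the alkylidene keto ester in preference to the enal (two acceptor groups make it far easier to reduce than a β,β-dialkyl enal), γ- rather than α-attack (cyclic transition state, ten- rather than twelve-membered ring) and ring closure rather than oligomerisation (slow addition at high dilution).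

**Step 13**
Reactants: 20 (6S,7R,8S,9R)-7-hydroxy-8,9-(isopropylidenedioxy)-(1(10)Z,4Z)-germacra-1(10),4,11(13)-trien-12,6-olide
Product: 21 (6S,7S,8S,9R)-7,8,9-trihydroxy-(1(10)Z,4Z)-germacra-1(10),4,11(13)-trien-12,6-olide
Conditions: AcOH–H2O 4:1, 40 °C
Reagents that add atoms: none
Why: Acid-catalysed acetal hydrolysis under weakly acidic conditions, which a cis,cis-cyclodeca-1,5-diene should tolerate without transannular cyclisation and which should not move the lactone from O6 to O8.

**Step 14**
Reactants: 21 (6S,7S,8S,9R)-7,8,9-trihydroxy-(1(10)Z,4Z)-germacra-1(10),4,11(13)-trien-12,6-olide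
Product: 22 (6S,7S,8R)-7,8-dihydroxy-9-oxo-(1(10)Z,4Z)-germacra-1(10),4,11(13)-trien-12,6-olide
Conditions: MnO2 (excess), CH2Cl2, rt
Reagents that add atoms: none
Why: Allylic alcohol oxidation with MnO2 should take only the allylic C9 carbinol and spare the secondary C8 and tertiary C7 alcohols, while the ring holds the new enone in the Z geometry.

**Step 15**
Reactants: 22 (6S,7S,8R)-7,8-dihydroxy-9-oxo-(1(10)Z,4Z)-germacra-1(10),4,11(13)-trien-12,6-olide; 23 angelic acid
Product: 24 (6S,7R,8R)-8-angeloyloxy-7-hydroxy-9-oxo-(1(10)Z,4Z)-germacra-1(10),4,11(13)-trien-12,6-olide (CNP0276177.1)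
Conditions: 23, 2,4,6-trichlorobenzoyl chloride, Et3N, toluene, rt, filtered; then 22, toluene, 70 °C
Reagents that add atoms: none
Why: Yamaguchi esterification through the preformed mixed anhydride, without DMAP, acylates the only secondary alcohol (C8–OH; the tertiary C7–OH is inert) and avoids the nucleophile-induced isomerisation of angelate to tiglate.

**Compound list**
1 | nerol | CC(C)=CCC/C(C)=C\CO | starting material
2 | neryl tert-butyldimethylsilyl ether | CC(C)=CCC/C(C)=C\CO[Si](C)(C)C(C)(C)C | intermediate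
3 | (Z)-6-[(tert-butyldimethylsilyl)oxy]-4-methylhex-4-enal | O=CCC/C(C)=C\CO[Si](C)(C)C(C)(C)C | intermediate
4 | (Z)-6-[(tert-butyldimethylsilyl)oxy]-4-methylhex-4-en-1-ol | OCCC/C(C)=C\CO[Si](C)(C)C(C)(C)C | intermediate
5 | (Z)-tert-butyl[(6-iodo-3-methylhex-2-en-1-yl)oxy]dimethylsilane | ICCC/C(C)=C\CO[Si](C)(C)C(C)(C)C | intermediate
6 | [(Z)-6-[(tert-butyldimethylsilyl)oxy]-4-methylhex-4-en-1-yl]triphenylphosphonium iodide | CC(C)(C)[Si](C)(C)OC/C=C(/C)CCC[P+](c1ccccc1)(c1ccccc1)c1ccccc1.[I-] | intermediate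
7 | dimethyl (4S,5S)-2,2-dimethyl-1,3-dioxolane-4,5-dicarboxylate | COC(=O)[C@H]1OC(C)(C)O[C@@H]1C(=O)OC | starting material
8 | potassium (4S,5S)-5-(methoxycarbonyl)-2,2-dimethyl-1,3-dioxolane-4-carboxylate | [K+].[O-]C(=O)[C@H]1OC(C)(C)O[C@@H]1C(=O)OC | intermediate
9 | methyl (4S,5S)-5-(chlorocarbonyl)-2,2-dimethyl-1,3-dioxolane-4-carboxylate | ClC(=O)[C@H]1OC(C)(C)O[C@@H]1C(=O)OC | intermediate
10 | methyl (4S,5S)-5-acetyl-2,2-dimethyl-1,3-dioxolane-4-carboxylate | CC(=O)[C@H]1OC(C)(C)O[C@@H]1C(=O)OC | intermediate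
11 | [(Z)-6-[(tert-butyldimethylsilyl)oxy]-4-methylhex-4-en-1-ylidene]triphenylphosphorane | CC(C)(C)[Si](C)(C)OC/C=C(/C)CCC=P(c1ccccc1)(c1ccccc1)c1ccccc1 | intermediate
12 | methyl (4S,5R)-5-[(2Z,6Z)-8-[(tert-butyldimethylsilyl)oxy]-6-methylocta-2,6-dien-2-yl]-2,2-dimethyl-1,3-dioxolane-4-carboxylate | CC(C)(C)[Si](C)(C)OC/C=C(/C)CC/C=C(/C)[C@H]1OC(C)(C)O[C@@H]1C(=O)OC | intermediate
13 | (4S,5R)-5-[(2Z,6Z)-8-[(tert-butyldimethylsilyl)oxy]-6-methylocta-2,6-dien-2-yl]-2,2-dimethyl-1,3-dioxolane-4-carbaldehyde | CC(C)(C)[Si](C)(C)OC/C=C(/C)CC/C=C(/C)[C@H]1OC(C)(C)O[C@@H]1C=O | intermediate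
14 | methyl acrylate | C=CC(=O)OC | starting material
15 | methyl 2-{hydroxy[(4R,5R)-5-[(2Z,6Z)-8-[(tert-butyldimethylsilyl)oxy]-6-methylocta-2,6-dien-2-yl]-2,2-dimethyl-1,3-dioxolan-4-yl]methyl}prop-2-enoate (carbinol epimers) | CC(C)(C)[Si](C)(C)OC/C=C(/C)CC/C=C(/C)[C@H]1OC(C)(C)O[C@@H]1C(O)C(=C)C(=O)OC | intermediate
16 | methyl 2-{hydroxy[(4R,5R)-5-[(2Z,6Z)-8-hydroxy-6-methylocta-2,6-dien-2-yl]-2,2-dimethyl-1,3-dioxolan-4-yl]methyl}prop-2-enoate (carbinol epimers) | OC/C=C(/C)CC/C=C(/C)[C@H]1OC(C)(C)O[C@@H]1C(O)C(=C)C(=O)OC | intermediate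
17 | methyl 2-{[(4S,5R)-2,2-dimethyl-5-[(2Z,6Z)-6-methyl-8-oxoocta-2,6-dien-2-yl]-1,3-dioxolan-4-yl]carbonyl}prop-2-enoate | O=C/C=C(/C)CC/C=C(/C)[C@H]1OC(C)(C)O[C@@H]1C(=O)C(=C)C(=O)OC | intermediate
18 | γ-trimethylsilyloxy allylchromium dichloride derived from 17 (trivalent chromium on C13, enal intact) | O=C/C=C(/C)CC/C=C(/C)[C@H]1OC(C)(C)O[C@@H]1/C(O[Si](C)(C)C)=C(/C(=O)OC)C[Cr](Cl)Cl | intermediate
19 | methyl (6S,7R,8S,9R)-6-hydroxy-8,9-(isopropylidenedioxy)-7-(trimethylsilyloxy)-(1(10)Z,4Z)-germacra-1(10),4,11(13)-trien-12-oate | O[C@H]1/C=C(/C)CC/C=C(/C)[C@H]2OC(C)(C)O[C@@H]2[C@@]1(O[Si](C)(C)C)C(=C)C(=O)OC | intermediate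
20 | (6S,7R,8S,9R)-7-hydroxy-8,9-(isopropylidenedioxy)-(1(10)Z,4Z)-germacra-1(10),4,11(13)-trien-12,6-olide | C=C1C(=O)O[C@H]2/C=C(/C)CC/C=C(/C)[C@H]3OC(C)(C)O[C@@H]3[C@@]12O | intermediate
21 | (6S,7S,8S,9R)-7,8,9-trihydroxy-(1(10)Z,4Z)-germacra-1(10),4,11(13)-trien-12,6-olide | C=C1C(=O)O[C@H]2/C=C(/C)CC/C=C(/C)[C@@H](O)[C@H](O)[C@@]12O | intermediate
22 | (6S,7S,8R)-7,8-dihydroxy-9-oxo-(1(10)Z,4Z)-germacra-1(10),4,11(13)-trien-12,6-olide | C=C1C(=O)O[C@H]2/C=C(/C)CC/C=C(/C)C(=O)[C@H](O)[C@@]12O | intermediate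
23 | angelic acid, (Z)-2-methylbut-2-enoic acid | C/C=C(/C)C(=O)O | starting material
24 | (6S,7R,8R)-8-angeloyloxy-7-hydroxy-9-oxo-(1(10)Z,4Z)-germacra-1(10),4,11(13)-trien-12,6-olide | C=C1C(=O)O[C@H]2/C=C(/C)CC/C=C(/C)C(=O)[C@H](OC(=O)/C(C)=C\C)[C@@]12O | target

**Step count and risks**

Total steps: 15. Longest linear sequence: 13 (steps 1–4 and 7–15, from nerol).

The three steps most likely to fail:

Step 12. Electron transfer may also reach the enal, the allyl radical may dimerise before divalent chromium captures it, the open chain may oligomerise, or the macrocyclic transition state may choose the other face of C7. The fallback separates generation of the nucleophile from the reduction of an enone. It sets out from 17: conjugate addition of Me3SiBr (CH2Cl2, −78 °C) should give the γ-trimethylsilyloxy allylic bromide F1. A Nozaki–Hiyama–Kishi allylation (CrCl2, THF, high dilution) then forms the allylchromium by oxidative addition into the C–Br bond, with no silyl chloride or ketyl-type radical near the enal. A chiral oxazoline–sulfonamide ligand on chromium can be added to impose reagent control on the aldehyde face. The same HCl work-up comes back to the route at 20.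

Step 11. The 2-methylene-3-oxo ester may dimerise by hetero-Diels–Alder reaction or polymerise, and the Z-enal may drift to E during oxidation and work-up. The fallback installs the methylene last, from a storable precursor. It sets out from 13: aldol addition of the lithium enolate of methyl acetate (LiN(i-Pr)2, THF, −78 °C) gives the β-hydroxy ester F2. HF·pyridine gives the diol F3, and Dess–Martin oxidation gives the β-keto ester enal F4, which enolises towards C11 and so protects C8. Mannich reaction with dimethylmethyleneiminium iodide gives the Mannich base F5. Quaternisation with MeI and elimination with NaHCO3 at 0 °C release 17 in the cyclisation solvent, free of oxidant residues, and the route resumes at 17.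

Step 15. Acylation of the hindered C8–OH may be slow, and heating with base may isomerise angelate to tiglate, epimerise C8, open the β-hydroxy ketone by retro-aldol cleavage or move the lactone to O8. The fallback builds the Z-olefin of the ester after the acylation. It sets out from 22: carbodiimide coupling (DCC, cat. DMAP, CH2Cl2, 0 °C) with 2-[bis(2,2,2-trifluoroethoxy)phosphoryl]propanoic acid, which has no double bond to isomerise, gives the phosphonate ester F6. Still–Gennari olefination with acetaldehyde (K2CO3, 18-crown-6, toluene, −20 °C) should give the Z-enoate and comes back to the route at 24.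

**Further compounds**
F1 | step 12 | methyl (E)-2-(bromomethyl)-3-[(4S,5R)-2,2-dimethyl-5-[(2Z,6Z)-6-methyl-8-oxoocta-2,6-dien-2-yl]-1,3-dioxolan-4-yl]-3-(trimethylsilyloxy)prop-2-enoate | O=C/C=C(/C)CC/C=C(/C)[C@H]1OC(C)(C)O[C@@H]1/C(O[Si](C)(C)C)=C(/C(=O)OC)CBr
F2 | step 11 | methyl 3-[(4R,5R)-5-[(2Z,6Z)-8-[(tert-butyldimethylsilyl)oxy]-6-methylocta-2,6-dien-2-yl]-2,2-dimethyl-1,3-dioxolan-4-yl]-3-hydroxypropanoate (carbinol epimers) | CC(C)(C)[Si](C)(C)OC/C=C(/C)CC/C=C(/C)[C@H]1OC(C)(C)O[C@@H]1C(O)CC(=O)OC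
F3 | step 11 | methyl 3-hydroxy-3-[(4R,5R)-5-[(2Z,6Z)-8-hydroxy-6-methylocta-2,6-dien-2-yl]-2,2-dimethyl-1,3-dioxolan-4-yl]propanoate (carbinol epimers) | OC/C=C(/C)CC/C=C(/C)[C@H]1OC(C)(C)O[C@@H]1C(O)CC(=O)OC
F4 | step 11 | methyl 3-[(4S,5R)-2,2-dimethyl-5-[(2Z,6Z)-6-methyl-8-oxoocta-2,6-dien-2-yl]-1,3-dioxolan-4-yl]-3-oxopropanoate | O=C/C=C(/C)CC/C=C(/C)[C@H]1OC(C)(C)O[C@@H]1C(=O)CC(=O)OC
F5 | step 11 | methyl 2-[(dimethylamino)methyl]-3-[(4S,5R)-2,2-dimethyl-5-[(2Z,6Z)-6-methyl-8-oxoocta-2,6-dien-2-yl]-1,3-dioxolan-4-yl]-3-oxopropanoate | O=C/C=C(/C)CC/C=C(/C)[C@H]1OC(C)(C)O[C@@H]1C(=O)C(CN(C)C)C(=O)OC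
F6 | step 15 | (6S,7R,8R)-8-{2-[bis(2,2,2-trifluoroethoxy)phosphoryl]propanoyloxy}-7-hydroxy-9-oxo-(1(10)Z,4Z)-germacra-1(10),4,11(13)-trien-12,6-olide | C=C1C(=O)O[C@H]2/C=C(/C)CC/C=C(/C)C(=O)[C@H](OC(=O)C(C)P(=O)(OCC(F)(F)F)OCC(F)(F)F)[C@@]12O
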